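The numbers in the tables were computed with made-up constants; the scatter is artificial.

Ask what the protic impurity costs in target at the end of a run, and let the answer say whether the next flask gets dried or goes in as it stands.

| flask | starting material | partner | protic impurity | initiator | remark | time |
|---|---|---|---|---|---|---|
| autumn | 0.050 M | 0.11 M | 0.0080 M | 0.80 mM | run made earlier |  |
| summer | 0.050 M | 0.075 M | 0.0080 M | 0.40 mM | run made earlier |  |
| Sunday's | 0.050 M | 0.0750 M | 0.00800 M | 0.80 mM |  | 40 h |
| Friday's | 0.050 M | 0.0750 M | 0.0150 M | 0.80 mM |  | 40 h |
| Wednesday's | 0.050 M | 0.0750 M | 0.0300 M | 0.80 mM |  | 40 h |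

| run | time / h | target / % |
|---|---|---|
| autumn | 2.00 | 20 |
| autumn | 3.00 | 27 |
| autumn | 4.00 | 34 |
| autumn | 6.00 | 40 |
| autumn | 10.0 | 51 |
| autumn | 15.0 | 54 |
| autumn | 25.0 | 58 |
| summer | 2.00 | 18 |
| summer | 3.00 | 21 |
| summer | 4.00 | 26 |
| summer | 6.00 | 33 |
| summer | 10.0 | 43 |
| summer | 15.0 | 48 |
| summer | 25.0 | 52 |

(readings scatter by 2 percentage points)

- the numbers in the tables scatter by 2 percentage points (one standard deviation)
- "hardly changes" means that all values lie within two and a half points (for a concentration: within two and a half percent of the largest)
- no earlier run changes the charge of protic impurity; that part of a forecast is a guess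

1. amount of target at the end, in percent of the starting material charged for Sunday's, Friday's, Wednesday's, in this order
2. how the row runs (hardly changes / rises, then falls / falls all the way / rises all the way / falls, then rises)

1. Take as the one quantity Sunday's protic load, 16.0%, which is the impurity charged as a fraction of the starting material charged, and set beside it Friday's load of 30.0% and Wednesday's of 60.0%.

2. Assume, as a guess since no earlier run varied the impurity, that one impurity spoils one starting material; the load is then the ceiling on that loss, and the impurity is the limiting reagent of it even on Wednesday's, whose load of 60.0% stays below the whole charge.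

3. Hold that ceiling against the autumn run, which carried the same load as Sunday's but more partner: it read 58% after 25.0 h, so 42.0% of its charge was not target at that time, more than its load, and on this assumption at least 26.0% of the autumn charge was not target for some other reason, as a reading with a scatter of 2 percentage points.

4. Decide not to dry yet, since on this reckoning drying Sunday's charge recovers at most 16.0% of the charge, less than the 42.0% that the autumn run did not show as target; keep partner and initiator as on Sunday's, change the impurity and leave the rest, and, on the same guess, commit to a row that falls by no more than 44 points, the difference between the loads.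

5. The forecast is sharper, with 54%, 50% and 42%, a row that falls all the way, in its words “so I expect a gentle fall”.

6. The flasks give 62.7%, 60.7% and 56.9% after 40 h, and the row falls all the way.

    initiator → 2 initiating radical (k = 1.90 × 10⁻⁵ s⁻¹)
    starting material + initiating radical → capped initiator + first chain carrier (k = 2500 L mol⁻¹ s⁻¹)
    partner + first chain carrier ⇌ target + second chain carrier (K = 0.190, k = 60.0 L mol⁻¹ s⁻¹)
    starting material + second chain carrier → by-product + first chain carrier (k = 770 L mol⁻¹ s⁻¹)
    2 second chain carrier → ended chains (k = 5.00 × 10⁶ L mol⁻¹ s⁻¹)
    starting material + protic impurity → quenched substrate (k = 4.50 × 10⁻⁴ L mol⁻¹ s⁻¹)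
    starting material + by-product ⇌ idle adduct, settled at all times (K = 520 L mol⁻¹)

Wednesday's flask still holds 69% of its impurity after 40.0 h, so it has spent a third of it. Multiply that spent share by Wednesday's load of 60.0% and get 18.3% of the charge, which is the quenched substrate in Wednesday's flask. Do the same for Sunday's flask, where the load of 16.0% and a spent share of 33.8% give 5.40% of the charge, and the quenched substrate stands at 5.40%.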